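The meeting opened on early times. At 2.50 d the grey run showed 23% of target and the green run 15%, yet by 6.00 d grey stood at 72%, so one speaker called the slow start an induction period.

| flask | starting material | precatalyst | remark | time |
|---|---|---|---|---|
| grey | 0.10 M | 1.8 mM | run made earlier |  |
| violet | 0.16 M | 1.8 mM | run made earlier |  |
| green | 0.20 M | 1.8 mM | run made earlier |  |
| north-west | 0.25 M | 1.8 mM |  | 30 d |
| south-west | 0.12 M | 1.8 mM |  | 30 d |

- grey (time / d: target / %): 2.50: 23; 6.00: 72; 12.0: 89; 30.0: 90
- violet (time / d: target / %): 8.00: 75; 15.0: 86; 25.0: 86; 30.0: 87
- green (time / d: target / %): 2.50: 15; 6.00: 55; 12.0: 81; 30.0: 82

(each reading ± 1.5 percentage points)

- the numbers in the tables scatter by 1.5 percentage points (one standard deviation)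

- the flask that ends with the higher amount of target, in percent of the starting material charged, or "neither" when 2 percentage points or less lies between them (north-west / south-west / neither)
- final target, as a percentage of the starting material charged, in north-west
- final target, as a percentage of the starting material charged, in south-west

A second speaker added that the grey run read 89% at 12.0 d and 90% at 30.0 d, against a scatter of 1.5 percentage points, so the target stops rising, and the question is where. A third pointed to the last readings, 90%, 87% and 82% at 0.10 M, 0.16 M and 0.20 M, which fall as the charge rises.

The chair asked which concentration sets the order of each route. The answer given was starting material. With the catalyst held fixed, a route taking one starting material goes as its concentration, and a route where two meet goes as its square, so the share lost should grow in proportion to the charge.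

The minute-taker, reckoning on their own account, pooled the grey, violet and green runs into s = 0.891 /M, the share of the charge missing from the plateau per molar of charge. That puts north-west at 77.7% and south-west at 89.3%, a gap of 12 points against a margin of 2 points.

The forecast named south-west, with 77% (71% to 81%) for north-west, a little lower than this reckoning, and 89% (86.5% to 91.5%) for south-west. Its ground was this: “That suggests a loss that is second order in starting material”.

    starting material + free catalyst → catalyst intermediate (k = 20.0 /M/h)
    2 starting material → self-condensation product (k = 0.00680 /M/h)
    catalyst intermediate → free catalyst + target (k = 1.40 /h)
    precatalyst → free catalyst (k = 0.0110 /h)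

The flasks gave 76.0% in north-west and 89.0% in south-west, so south-west ended higher, with 0.960 /M and 0.913 /M missing per molar of charge, against s = 0.891 /M. In south-west, precatalyst turned into free catalyst with a half-life of 2.6 d and stood at 1.91% of the catalyst charged by 15.0 d, while after 3.00 d the step to self-condensation product had 79% of its turnover behind it and the step releasing target 30%. A neighbour of south-west charged with 0.20 M of starting material, for which s reckons 82.2%, ended at 80.9% of target.

(The earlier runs and the new flask come from a simulation with constants of no real substance.)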